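## The problem

The target is a cyclohexene with two 5,7-dimethoxycoumarin-8-yl units on adjacent ring carbons: coumarin A through a secondary carbinol on C1, coumarin B bonded directly to C2. C3=C4(Me) is the only ring alkene and C6, next to C1, is a gem-dimethyl quaternary carbon. Three contiguous stereocentres are needed: C1 (S) and C2 (R), trans on the ring, and the exocyclic carbinol (S). C2 is allylic and remote from any carbonyl group, so it cannot be corrected by equilibration and must be made with absolute control. C1 is best set together with C2, and the carbinol can then be derived from C1, whose two carbon neighbours (quaternary C6 against tertiary C2) differ enough to steer a nucleophile. Both arenes are joined through C8, the carbon flanked by the lactone oxygen and the 7-methoxy group, so an intact aryl nucleophile or electrophile would have to react at a doubly ortho-substituted position next to a congested ring carbon. The sensitive functions are the carbinol (on a trioxygenated arene, it ionises readily under acid), the two lactones (they tolerate neither organometallic reagents nor hydrides and must appear late) and the C2–H bond (allylic and benzylic at once). The feature that opens the key step is the benzene ring of coumarin B: a 1,3,5-trioxygenated ring attached through the carbon between two oxygens. Its six carbons can be divided into the two carbons of an alkyne on C2 and the four carbons of 3-methoxycyclobutenone, so C2 need carry only a slim alkyne when its configuration is set.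

## Retrosynthesis

**Coumarin rings last.** After removal of the carbinol silyl group (37), the two pyranone rings of target 38 are cut at C4–C4a and at the lactone C–O bond. This gives the bis(aryl propiolate) 36 and then bisphenol 35. Preformed coumarins would not survive the organolithium, hydride and fluoride steps needed earlier, whereas 35 carries only two plain phenols. The forward reaction must close two rings by 6-endo hydroarylation. Each arene has exactly one free position ortho to the ester oxygen, and that position is ortho and para to methoxy groups.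

**Telling the ring-B oxygens apart.** Bisphenol 35 is traced through methyl ether 33 to phenol 32. In 32 ring B carries one free hydroxyl and one triisopropylsilyl ether, ring A's phenol is a methoxymethyl ether, and the carbinol is a tert-butyldimethylsilyl ether. Either ortho oxygen of ring B may become the lactone oxygen, so the only demand is that one be methylated before the other is freed.

**Ring B from an alkyne (key disconnection).** In 32 the benzene ring of ring B is cut at two bonds: from the carbon bonded to C2 to the C–OH carbon, and from the C–OSi carbon to its CH neighbour. The fragments are siloxyalkyne 25 and 3-methoxycyclobut-2-en-1-one 27 (from 26), which supplies C–OH, CH, C–OMe and CH. The neighbouring options are to attach a complete 2,4,6-trioxygenated aryl group to C2 through its most hindered carbon, or to carry that aryl group on an acceptor before the ring exists. The alkyne cut reduces ring B to a two-carbon, rod-shaped substituent and adds no stereocentre in the forward step. It asks for regioselective union of ketene and alkyne, and for survival of the silyl ether, the acetal and the ring alkene under neutral heating.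

**The ynol ether.** 25 goes back to terminal alkyne 22 by oxidation of the acetylide at its terminus and O-silylation, and 22 to alcohol 21 and silylalkyne 20. An ester at C2 as ynolate source was rejected because it would put an acidic, epimerisable C–H at C2.

**The carbinol.** The carbinol C–H bond of 20 is cut to ketone 19, and the carbonyl–arene bond to aldehyde 14 and aryllithium 17 (from 16, from phenol 15). Hydride addition to 19 is the stereo-determining event because the Felkin–Anh model, with C6 as the large group, predicts the (S)-carbinol only when hydride is the incoming group. Direct aryl addition to 14 is predicted to give the epimer. Aldehyde 14 has no arene and only two stereocentres.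

**The ring alkene.** 14 comes from alcohol 13, whose C3=C4 bond is cut by ring-closing metathesis to acyclic diene 12. Opening the ring turns the trans C1/C2 relationship into an acyclic anti relationship.

**C1–C2 and both ring stereocentres.** 12 is the reduced Ireland–Claisen product (through 10 and 11) of ester 9. Cutting C1–C2 gives acid 8 and (S)-allylic alcohol 5. Conjugate alkynylation of a ring enone was considered for this bond. It would need an α-branched, hindered acceptor without a dependable asymmetric version, and the trans preference at C1 beside the gem-dimethyl group is small. The sigmatropic route sets C2 by chirality transfer from the carbinol of 5 and C1 by enolate geometry, in one chair transition state.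

**Sources.** Acid 8 is the methylenation product of keto acid 7, the ozonolysis product of isophorone 6. Isophorone thus supplies C1, C6 with both methyl groups, C5, C4 and the C4 methyl group. Alcohol 5 comes from enynone 4 by oxazaborolidine reduction, 4 from ynal 3, and 3 from (triisopropylsilyl)acetylene 1.

## Roads not taken

**Alternative 1:** The cut is at both carbon–carbon bonds of the carbinol carbon. Forward, the C1 boronic ester A2, which already carries ring B at C2, takes up a dihalomethyl carbenoid (Matteson homologation). The ring-A aryllithium A3 then displaces the remaining chloride by a second 1,2-shift on boron, and oxidation gives carbinol A1.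
- Merits: the carbinol carbon comes from a one-carbon reagent, three components are joined in one flask, and C1 migrates with retention.
- Weak points: the carbinol configuration is decided in the insertion and displacement, where an achiral boron diol leaves only the congested C1/C2 environment in control. The second shift needs a doubly ortho-substituted aryllithium to form an ate complex at a boron wedged between C6 and the new α-chloro centre. A2 presupposes that ring B has already been attached to C2 through its most hindered carbon, which this plan does not address.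
- Comparison: for the carbinol alone this road is shorter than the three steps (11–13) spent here. The chosen plan offers a hydride addition whose facial bias can be read from the substrate, and a solution for the C2–aryl bond.

**Alternative 2:** The cut is at the C4–C4a bond of each pyranone. Forward, a cationic gold catalyst converts bis(aryl propiolate) A5 into both coumarins by 6-endo-dig hydroarylation, giving A4, the triethylsilyl ether of the target.
- Merits: the lactones arrive after all basic and reducing steps, each arene offers a single activated position, and two rings form in one operation.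
- Weak points: as a strategy it solves only the periphery. A5 already contains the whole skeleton, all three stereocentres and the hindered C2–aryl bond.
- Comparison: in its own domain it is as good as anything here, and the chosen plan uses the same closure as its endgame (steps 21 and 22). What the chosen plan adds is an earlier strategic step that removes the problem of attaching ring B.

**Alternative 3:** The cut is at C2–C3 and C1–C6. Forward, 2′-hydroxychalcone A7, held by a chiral borate through phenol and carbonyl, is attacked at C2 by the CH2 end of silyloxydiene A8. The enolate then closes onto the dimethyl-substituted end to give cyclohexanone A6 with trans C1/C2.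
- Merits: the most convergent road. Both arenes, all six ring carbons and both ring stereocentres come from one catalytic asymmetric step, with trans geometry copied from the (E)-enone.
- Weak points: the diene end that must bond to C1 is fully substituted, so the second bond forms in a separate, reversible conjugate addition that may stop halfway. The β-aryl group of A7 is doubly ortho-substituted and shields C2. The product is a C4 ketone whose enol ether points toward C5, so the C3=C4(Me) alkene still needs regioselective enolisation toward C3 beside an acidic C1–H, then triflation and methylation.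
- Comparison: if the annulation works, this road is clearly shorter than the 23 steps proposed here. The chosen plan forms no bond at a carbon that already bears the hindered aryl group, and every stereocentre rests on a well-understood transition state (sigmatropic chair, Felkin–Anh).

Key step: step 18

Assumption: cyclobutane-1,3-dione 26 (which exists as 3-hydroxycyclobut-2-en-1-one) is taken as a purchasable compound.

## Route

Step 1
Reactants: 1 (triisopropylsilyl)acetylene
Product: 3 3-(triisopropylsilyl)prop-2-ynal, via lithium (triisopropylsilyl)acetylide 2 (not isolated)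
Conditions: n-BuLi, THF, −78 °C; DMF, −78 °C to rt; aq. NH4Cl
Reagents that add atoms: N,N-dimethylformamide, CN(C)C=O
Why: Formylation of a lithium acetylide with a formamide (Bouveault aldehyde synthesis); the hemiaminal alkoxide persists until the quench, so no second addition occurs.

Step 2
Reactants: 3 3-(triisopropylsilyl)prop-2-ynal
Product: 4 (E)-6-(triisopropylsilyl)hex-3-en-5-yn-2-one
Conditions: Ph3P=CHC(O)CH3, CH2Cl2, rt
Reagents that add atoms: (acetylmethylene)triphenylphosphorane, CC(=O)C=P(c1ccccc1)(c1ccccc1)c1ccccc1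
Why: Wittig olefination with a stabilised ylide should give the (E)-enone; the ynal is reactive and cannot enolise.

Step 3
Reactants: 4 (E)-6-(triisopropylsilyl)hex-3-en-5-yn-2-one
Product: 5 (S,E)-6-(triisopropylsilyl)hex-3-en-5-yn-2-ol
Conditions: (R)-1-methyl-3,3-diphenyltetrahydro-1H,3H-pyrrolo[1,2-c][1,3,2]oxazaborole (20 mol %), catecholborane, PhMe, −78 °C
Reagents that add atoms: none
Why: Corey–Bakshi–Shibata reduction; the enynyl group acts as the large and methyl as the small substituent, so the (R)-oxazaborolidine should deliver hydride to the face giving the (S)-alcohol, and catecholborane at low temperature avoids hydroboration.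

Step 4
Reactants: 6 isophorone (3,5,5-trimethylcyclohex-2-en-1-one)
Product: 7 3,3-dimethyl-5-oxohexanoic acid
Conditions: O3, EtOAc/AcOH, 0 °C; then 30% H2O2, 50 °C
Reagents that add atoms: ozone, [O-][O+]=O; hydrogen peroxide, OO
Why: Ozonolysis with oxidative work-up; the enone alkene is cleaved and the resulting 1,2-dicarbonyl unit is cut by peroxide with loss of the former C2 as formic acid, a classical degradation of isophorone.

Step 5
Reactants: 7 3,3-dimethyl-5-oxohexanoic acid
Product: 8 3,3,5-trimethylhex-5-enoic acid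
Conditions: Ph3PCH3Br, KOtBu (2.5 equiv), THF, 0 °C to reflux; then aq. HCl
Reagents that add atoms: methyltriphenylphosphonium bromide, C[P+](c1ccccc1)(c1ccccc1)c1ccccc1.[Br-]
Why: Wittig methylenation of the methyl ketone; the acid is carried as its potassium carboxylate, which is inert to the ylide.

Step 6
Reactants: 8 3,3,5-trimethylhex-5-enoic acid; 5 (S,E)-6-(triisopropylsilyl)hex-3-en-5-yn-2-ol
Product: 9 (S,E)-6-(triisopropylsilyl)hex-3-en-5-yn-2-yl 3,3,5-trimethylhex-5-enoate
Conditions: DCC, 4-(dimethylamino)pyridine (cat.), CH2Cl2, 0 °C to rt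
Reagents that add atoms: none
Why: Steglich esterification; the carbinol C–O bond is not broken, so the (S) configuration is retained.

Step 7
Reactants: 9 (S,E)-6-(triisopropylsilyl)hex-3-en-5-yn-2-yl 3,3,5-trimethylhex-5-enoate
Product: 12 (2S,3R,E)-2-(2,4-dimethylpent-4-en-2-yl)-3-[(triisopropylsilyl)ethynyl]hex-4-en-1-ol, via silyl ketene acetal 10 (not isolated), via trimethylsilyl ester 11 (not isolated)
Conditions: LiN(iPr)2, THF, −78 °C; Me3SiCl, Et3N, −78 °C to 50 °C; then LiAlH4, 0 °C
Reagents that add atoms: none
Why: Ireland–Claisen rearrangement, then reduction of the silyl ester; in THF without polar additive the ester should give the E(O)-enolate, trapped as the (E)-silyl ketene acetal. In the chair transition state the carbinol methyl and the alkynyl group of the (E)-alkene are equatorial, so the (S)-carbinol fixes C2 as R, and the axial tert-alkyl group on the enolate carbon gives the anti relationship (C1, S) that becomes trans on the ring.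

Step 8
Reactants: 12 (2S,3R,E)-2-(2,4-dimethylpent-4-en-2-yl)-3-[(triisopropylsilyl)ethynyl]hex-4-en-1-ol
Product: 13 {(1S,2R)-4,6,6-trimethyl-2-[(triisopropylsilyl)ethynyl]cyclohex-3-en-1-yl}methanol
Conditions: second-generation Grubbs catalyst (H2IMes)(PCy3)Cl2Ru=CHPh (5 mol %), CH2Cl2, 40 °C
Reagents that add atoms: none
Why: Ring-closing metathesis of a 1,7-diene to a trisubstituted cyclohexene with loss of propene; the gem-dimethyl group favours closure and the triisopropylsilyl-capped alkyne is too hindered for enyne metathesis.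

Step 9
Reactants: 13 {(1S,2R)-4,6,6-trimethyl-2-[(triisopropylsilyl)ethynyl]cyclohex-3-en-1-yl}methanol
Product: 14 (1S,2R)-4,6,6-trimethyl-2-[(triisopropylsilyl)ethynyl]cyclohex-3-ene-1-carbaldehyde
Conditions: Dess–Martin periodinane, NaHCO3, CH2Cl2, 0 °C to rt
Reagents that add atoms: none
Why: Dess–Martin oxidation under buffered, non-basic conditions, so the α-stereocentre C1 of the aldehyde should not epimerise.

Step 10
Reactants: 15 3,5-dimethoxyphenol
Product: 16 1,3-dimethoxy-5-(methoxymethoxy)benzene
Conditions: NaH, DMF, 0 °C; MOMCl, 0 °C to rt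
Reagents that add atoms: chloromethyl methyl ether, COCCl
Why: Williamson etherification; the acetal protects the phenol and later directs lithiation.

Step 11
Reactants: 16 1,3-dimethoxy-5-(methoxymethoxy)benzene; 14 (1S,2R)-4,6,6-trimethyl-2-[(triisopropylsilyl)ethynyl]cyclohex-3-ene-1-carbaldehyde
Product: 18 [2,4-dimethoxy-6-(methoxymethoxy)phenyl]{(1S,2R)-4,6,6-trimethyl-2-[(triisopropylsilyl)ethynyl]cyclohex-3-en-1-yl}methanol (both carbinol epimers), via aryllithium 17 (not isolated)
Conditions: n-BuLi, THF, 0 °C; then 14, −78 °C; aq. NH4Cl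
Reagents that add atoms: none
Why: Directed ortho-metalation between the chelating acetal oxygen and a methoxy group, then 1,2-addition to the aldehyde; both carbinol epimers are acceptable because this centre is erased in step 12.

Step 12
Reactants: 18 [2,4-dimethoxy-6-(methoxymethoxy)phenyl]{(1S,2R)-4,6,6-trimethyl-2-[(triisopropylsilyl)ethynyl]cyclohex-3-en-1-yl}methanol (both carbinol epimers)
Product: 19 [2,4-dimethoxy-6-(methoxymethoxy)phenyl]{(1S,2R)-4,6,6-trimethyl-2-[(triisopropylsilyl)ethynyl]cyclohex-3-en-1-yl}methanone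
Conditions: Dess–Martin periodinane, NaHCO3, CH2Cl2, rt
Reagents that add atoms: none
Why: Dess–Martin oxidation of the benzylic alcohol; neutral conditions leave C1, now α to an aryl ketone, untouched.

Step 13
Reactants: 19 [2,4-dimethoxy-6-(methoxymethoxy)phenyl]{(1S,2R)-4,6,6-trimethyl-2-[(triisopropylsilyl)ethynyl]cyclohex-3-en-1-yl}methanone
Product: 20 (S)-[2,4-dimethoxy-6-(methoxymethoxy)phenyl]{(1S,2R)-4,6,6-trimethyl-2-[(triisopropylsilyl)ethynyl]cyclohex-3-en-1-yl}methanol
Conditions: LiAlH4, THF, −78 °C to 0 °C
Reagents that add atoms: none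
Why: Felkin–Anh-controlled hydride addition; quaternary C6 stands anti to the incoming hydride, which passes the C1–H, and this should give the (S)-carbinol. A small hydride is chosen because the doubly ortho-substituted aryl ketone is shielded.

Step 14
Reactants: 20 (S)-[2,4-dimethoxy-6-(methoxymethoxy)phenyl]{(1S,2R)-4,6,6-trimethyl-2-[(triisopropylsilyl)ethynyl]cyclohex-3-en-1-yl}methanol
Product: 21 (S)-[2,4-dimethoxy-6-(methoxymethoxy)phenyl][(1S,2R)-2-ethynyl-4,6,6-trimethylcyclohex-3-en-1-yl]methanol
Conditions: Bu4NF, THF, 0 °C to rt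
Reagents that add atoms: none
Why: Fluoride-induced protodesilylation of the alkynylsilane; no other silyl group is present at this stage.

Step 15
Reactants: 21 (S)-[2,4-dimethoxy-6-(methoxymethoxy)phenyl][(1S,2R)-2-ethynyl-4,6,6-trimethylcyclohex-3-en-1-yl]methanol
Product: 22 tert-butyl{(S)-[2,4-dimethoxy-6-(methoxymethoxy)phenyl][(1S,2R)-2-ethynyl-4,6,6-trimethylcyclohex-3-en-1-yl]methoxy}dimethylsilane
Conditions: tBuMe2SiOTf, 2,6-lutidine, CH2Cl2, 0 °C to rt
Reagents that add atoms: tert-butyldimethylsilyl triflate, CC(C)(C)[Si](C)(C)OS(=O)(=O)C(F)(F)F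
Why: O-silylation with a silyl triflate, reactive enough for the hindered carbinol; the amine base does not deprotonate the terminal alkyne.

Step 16
Reactants: 22 tert-butyl{(S)-[2,4-dimethoxy-6-(methoxymethoxy)phenyl][(1S,2R)-2-ethynyl-4,6,6-trimethylcyclohex-3-en-1-yl]methoxy}dimethylsilane
Product: 25 tert-butyl{(S)-[2,4-dimethoxy-6-(methoxymethoxy)phenyl]{(1S,2R)-4,6,6-trimethyl-2-[(triisopropylsilyloxy)ethynyl]cyclohex-3-en-1-yl}methoxy}dimethylsilane, via lithium acetylide 23 (not isolated), via lithium ynolate 24 (not isolated)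
Conditions: n-BuLi, THF, −78 °C; LiOOtBu (from tBuOOH, LiN(SiMe3)2), −78 °C to 0 °C; iPr3SiOTf, −78 °C
Reagents that add atoms: tert-butyl hydroperoxide, CC(C)(C)OO; triisopropylsilyl triflate, CC(C)[Si](OS(=O)(=O)C(F)(F)F)(C(C)C)C(C)C
Why: Electrophilic oxygenation of the lithium acetylide by lithium tert-butylperoxide gives the lithium ynolate, a known entry to siloxyalkynes from terminal alkynes; the bulky silyl triflate should silylate on oxygen and give an ynol ether stable enough to handle.

Step 17
Reactants: 26 cyclobutane-1,3-dione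
Product: 27 3-methoxycyclobut-2-en-1-one
Conditions: Me3SiCHN2, MeOH/PhMe, 0 °C
Reagents that add atoms: (trimethylsilyl)diazomethane, C[Si](C)(C)C=[N+]=[N-]
Why: O-methylation of a strongly acidic vinylogous acid by diazomethane released in situ; no nucleophile is present that could open the strained ring.

Step 18
Reactants: 25 tert-butyl{(S)-[2,4-dimethoxy-6-(methoxymethoxy)phenyl]{(1S,2R)-4,6,6-trimethyl-2-[(triisopropylsilyloxy)ethynyl]cyclohex-3-en-1-yl}methoxy}dimethylsilane; 27 3-methoxycyclobut-2-en-1-one
Product: 32 2-[(1R,6S)-6-{(S)-(tert-butyldimethylsilyloxy)[2,4-dimethoxy-6-(methoxymethoxy)phenyl]methyl}-3,5,5-trimethylcyclohex-2-en-1-yl]-5-methoxy-3-(triisopropylsilyloxy)phenol, via vinylketene 28 (not isolated), via vinylcyclobutenone 29 (not isolated), via dienylketene 30 (not isolated), via cyclohexadienone 31 (not isolated)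
Conditions: PhMe, 110 °C, sealed tube
Reagents that add atoms: none
Why: Danheiser benzannulation. Heating opens 27 by 4π electrocyclic ring opening to vinylketene 28. Its carbonyl carbon bonds to the alkyne carbon of 25 that bears C2 (the nucleophilic carbon of the ynol ether) and its α-carbon to the oxygen-bearing carbon in a [2+2] cycloaddition, giving vinylcyclobutenone 29. 29 opens (4π) to dienylketene 30, which closes the six-membered carbocycle by thermal 6π electrocyclisation to cyclohexadienone 31, and tautomerisation gives phenol 32. The closest precedent is the thermal union of 3-alkyl- or 3-arylcyclobutenones with triisopropylsiloxyalkynes to give resorcinol monosilyl ethers; the 3-alkoxy member is a less used ketene source. No stereocentre is formed, and C1, C2 and the carbinol are spectators under neutral conditions. The selectivity needed is regiochemical and is fixed by the polarisation of the siloxyalkyne, which places the carbon bonded to C2 between the new C–OH and C–OSi carbons with methoxy para.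

Step 19
Reactants: 32 2-[(1R,6S)-6-{(S)-(tert-butyldimethylsilyloxy)[2,4-dimethoxy-6-(methoxymethoxy)phenyl]methyl}-3,5,5-trimethylcyclohex-2-en-1-yl]-5-methoxy-3-(triisopropylsilyloxy)phenol
Product: 33 tert-butyl{(S)-{(1S,2R)-2-[2,4-dimethoxy-6-(triisopropylsilyloxy)phenyl]-4,6,6-trimethylcyclohex-3-en-1-yl}[2,4-dimethoxy-6-(methoxymethoxy)phenyl]methoxy}dimethylsilane
Conditions: MeI, K2CO3, acetone, reflux
Reagents that add atoms: iodomethane, CI
Why: Williamson methylation of the only free phenol; anhydrous carbonate should leave the aryl silyl ether in place, which keeps the two ortho oxygens of ring B distinct.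

Step 20
Reactants: 33 tert-butyl{(S)-{(1S,2R)-2-[2,4-dimethoxy-6-(triisopropylsilyloxy)phenyl]-4,6,6-trimethylcyclohex-3-en-1-yl}[2,4-dimethoxy-6-(methoxymethoxy)phenyl]methoxy}dimethylsilane
Product: 35 2-[(1R,6S)-6-{(S)-(tert-butyldimethylsilyloxy)(2-hydroxy-4,6-dimethoxyphenyl)methyl}-3,5,5-trimethylcyclohex-2-en-1-yl]-3,5-dimethoxyphenol, via aryl trimethylsilyl ether 34 (not isolated)
Conditions: Me3SiOTf, 2,2′-bipyridyl, CH2Cl2, 0 °C; then Bu4NF, THF, 0 °C
Reagents that add atoms: none
Why: Acetal cleavage by a silyl triflate/bipyridyl pair, which converts aromatic methoxymethyl ethers into aryl silyl ethers without free protic acid and spares alkyl silyl ethers, so the ionisable benzylic position is not exposed. Fluoride at 0 °C then cleaves both aryl silyl ethers, while the hindered secondary silyl ether reacts far more slowly.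

Step 21
Reactants: 35 2-[(1R,6S)-6-{(S)-(tert-butyldimethylsilyloxy)(2-hydroxy-4,6-dimethoxyphenyl)methyl}-3,5,5-trimethylcyclohex-2-en-1-yl]-3,5-dimethoxyphenol
Product: 36 2-[(1R,6S)-6-{(S)-(tert-butyldimethylsilyloxy)[2,4-dimethoxy-6-(propioloyloxy)phenyl]methyl}-3,5,5-trimethylcyclohex-2-en-1-yl]-3,5-dimethoxyphenyl propiolate
Conditions: propiolic acid, DCC, 4-(dimethylamino)pyridine (cat.), CH2Cl2, 0 °C
Reagents that add atoms: propiolic acid, C#CC(=O)O
Why: Steglich esterification of both phenols; low temperature and little amine catalyst limit conjugate addition to the propiolate.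

Step 22
Reactants: 36 2-[(1R,6S)-6-{(S)-(tert-butyldimethylsilyloxy)[2,4-dimethoxy-6-(propioloyloxy)phenyl]methyl}-3,5,5-trimethylcyclohex-2-en-1-yl]-3,5-dimethoxyphenyl propiolate
Product: 37 8-[(1R,6S)-6-{(S)-(tert-butyldimethylsilyloxy)(5,7-dimethoxy-2-oxo-2H-chromen-8-yl)methyl}-3,5,5-trimethylcyclohex-2-en-1-yl]-5,7-dimethoxy-2H-chromen-2-one
Conditions: AuCl(PPh3) (10 mol %), AgOTf (10 mol %), ClCH2CH2Cl, rt
Reagents that add atoms: none
Why: Twofold intramolecular hydroarylation by cationic monovalent gold; each activated alkyne is attacked 6-endo-dig by the only free ortho carbon, which is ortho and para to methoxy groups, and protodeauration gives the coumarins.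

Step 23
Reactants: 37 8-[(1R,6S)-6-{(S)-(tert-butyldimethylsilyloxy)(5,7-dimethoxy-2-oxo-2H-chromen-8-yl)methyl}-3,5,5-trimethylcyclohex-2-en-1-yl]-5,7-dimethoxy-2H-chromen-2-one
Product: 38 8-[(1R,6S)-6-{(S)-(5,7-dimethoxy-2-oxo-2H-chromen-8-yl)(hydroxy)methyl}-3,5,5-trimethylcyclohex-2-en-1-yl]-5,7-dimethoxy-2H-chromen-2-one (CNP0324863.2)
Conditions: HF·pyridine, pyridine, THF, 0 °C to rt
Reagents that add atoms: none
Why: Fluoride cleavage of the silyl ether under buffered conditions that should neither open the lactones nor ionise the benzylic alcohol.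

## Compound list

1 | (triisopropylsilyl)acetylene | C#C[Si](C(C)C)(C(C)C)C(C)C | starting material
2 | lithium (triisopropylsilyl)acetylide | [Li]C#C[Si](C(C)C)(C(C)C)C(C)C | intermediate
3 | 3-(triisopropylsilyl)prop-2-ynal | O=CC#C[Si](C(C)C)(C(C)C)C(C)C | intermediate
4 | (E)-6-(triisopropylsilyl)hex-3-en-5-yn-2-one | CC(=O)/C=C/C#C[Si](C(C)C)(C(C)C)C(C)C | intermediate
5 | (S,E)-6-(triisopropylsilyl)hex-3-en-5-yn-2-ol | C[C@H](O)/C=C/C#C[Si](C(C)C)(C(C)C)C(C)C | intermediate
6 | isophorone (3,5,5-trimethylcyclohex-2-en-1-one) | CC1=CC(=O)CC(C)(C)C1 | starting material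
7 | 3,3-dimethyl-5-oxohexanoic acid | CC(=O)CC(C)(C)CC(=O)O | intermediate
8 | 3,3,5-trimethylhex-5-enoic acid | C=C(C)CC(C)(C)CC(=O)O | intermediate
9 | (S,E)-6-(triisopropylsilyl)hex-3-en-5-yn-2-yl 3,3,5-trimethylhex-5-enoate | C=C(C)CC(C)(C)CC(=O)O[C@@H](C)/C=C/C#C[Si](C(C)C)(C(C)C)C(C)C | intermediate
10 | (E)-trimethylsilyl ketene acetal of ester 9 (silyloxy trans to the tert-alkyl group) | C=C(C)CC(C)(C)/C=C(/O[Si](C)(C)C)O[C@@H](C)/C=C/C#C[Si](C(C)C)(C(C)C)C(C)C | intermediate
11 | trimethylsilyl (2S,3R,E)-2-(2,4-dimethylpent-4-en-2-yl)-3-[(triisopropylsilyl)ethynyl]hex-4-enoate | C[Si](C)(C)OC(=O)[C@@H]([C@H](C#C[Si](C(C)C)(C(C)C)C(C)C)/C=C/C)C(C)(C)CC(C)=C | intermediate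
12 | (2S,3R,E)-2-(2,4-dimethylpent-4-en-2-yl)-3-[(triisopropylsilyl)ethynyl]hex-4-en-1-ol | OC[C@@H]([C@H](C#C[Si](C(C)C)(C(C)C)C(C)C)/C=C/C)C(C)(C)CC(C)=C | intermediate
13 | {(1S,2R)-4,6,6-trimethyl-2-[(triisopropylsilyl)ethynyl]cyclohex-3-en-1-yl}methanol | OC[C@H]1[C@H](C#C[Si](C(C)C)(C(C)C)C(C)C)C=C(C)CC1(C)C | intermediate
14 | (1S,2R)-4,6,6-trimethyl-2-[(triisopropylsilyl)ethynyl]cyclohex-3-ene-1-carbaldehyde | O=C[C@H]1[C@H](C#C[Si](C(C)C)(C(C)C)C(C)C)C=C(C)CC1(C)C | intermediate
15 | 3,5-dimethoxyphenol | COc1cc(O)cc(OC)c1 | starting material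
16 | 1,3-dimethoxy-5-(methoxymethoxy)benzene | COCOc1cc(OC)cc(OC)c1 | intermediate
17 | [2,4-dimethoxy-6-(methoxymethoxy)phenyl]lithium | [Li]c1c(OC)cc(OC)cc1OCOC | intermediate
18 | [2,4-dimethoxy-6-(methoxymethoxy)phenyl]{(1S,2R)-4,6,6-trimethyl-2-[(triisopropylsilyl)ethynyl]cyclohex-3-en-1-yl}methanol (both carbinol epimers) | COCOc1cc(OC)cc(OC)c1C(O)[C@H]1[C@H](C#C[Si](C(C)C)(C(C)C)C(C)C)C=C(C)CC1(C)C | intermediate
19 | [2,4-dimethoxy-6-(methoxymethoxy)phenyl]{(1S,2R)-4,6,6-trimethyl-2-[(triisopropylsilyl)ethynyl]cyclohex-3-en-1-yl}methanone | COCOc1cc(OC)cc(OC)c1C(=O)[C@H]1[C@H](C#C[Si](C(C)C)(C(C)C)C(C)C)C=C(C)CC1(C)C | intermediate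
20 | (S)-[2,4-dimethoxy-6-(methoxymethoxy)phenyl]{(1S,2R)-4,6,6-trimethyl-2-[(triisopropylsilyl)ethynyl]cyclohex-3-en-1-yl}methanol | COCOc1cc(OC)cc(OC)c1[C@@H](O)[C@H]1[C@H](C#C[Si](C(C)C)(C(C)C)C(C)C)C=C(C)CC1(C)C | intermediate
21 | (S)-[2,4-dimethoxy-6-(methoxymethoxy)phenyl][(1S,2R)-2-ethynyl-4,6,6-trimethylcyclohex-3-en-1-yl]methanol | COCOc1cc(OC)cc(OC)c1[C@@H](O)[C@H]1[C@H](C#C)C=C(C)CC1(C)C | intermediate
22 | tert-butyl{(S)-[2,4-dimethoxy-6-(methoxymethoxy)phenyl][(1S,2R)-2-ethynyl-4,6,6-trimethylcyclohex-3-en-1-yl]methoxy}dimethylsilane | COCOc1cc(OC)cc(OC)c1[C@@H](O[Si](C)(C)C(C)(C)C)[C@H]1[C@H](C#C)C=C(C)CC1(C)C | intermediate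
23 | lithium acetylide of 22 (C2–C≡C–Li) | COCOc1cc(OC)cc(OC)c1[C@@H](O[Si](C)(C)C(C)(C)C)[C@H]1[C@H](C#C[Li])C=C(C)CC1(C)C | intermediate
24 | lithium ynolate of 22 (C2–C≡C–OLi) | COCOc1cc(OC)cc(OC)c1[C@@H](O[Si](C)(C)C(C)(C)C)[C@H]1[C@H](C#CO[Li])C=C(C)CC1(C)C | intermediate
25 | tert-butyl{(S)-[2,4-dimethoxy-6-(methoxymethoxy)phenyl]{(1S,2R)-4,6,6-trimethyl-2-[(triisopropylsilyloxy)ethynyl]cyclohex-3-en-1-yl}methoxy}dimethylsilane | COCOc1cc(OC)cc(OC)c1[C@@H](O[Si](C)(C)C(C)(C)C)[C@H]1[C@H](C#CO[Si](C(C)C)(C(C)C)C(C)C)C=C(C)CC1(C)C | intermediate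
26 | cyclobutane-1,3-dione | O=C1CC(=O)C1 | starting material
27 | 3-methoxycyclobut-2-en-1-one | COC1=CC(=O)C1 | intermediate
28 | (1-methoxyvinyl)ketene (3-methoxybuta-1,3-dien-1-one) | C=C(OC)C=C=O | intermediate
29 | 4-(1-methoxyvinyl)-3-(triisopropylsilyloxy)cyclobut-2-en-1-one carrying at its C2 the ring carbon C2 of 25 (new ring carbon unassigned) | COCOc1cc(OC)cc(OC)c1[C@@H](O[Si](C)(C)C(C)(C)C)[C@H]1[C@H](C2=C(O[Si](C(C)C)(C(C)C)C(C)C)C(C(OC)=C)C2=O)C=C(C)CC1(C)C | intermediate
30 | dienylketene from 29: O=C=C(ring C2)–C(OSi(iPr)3)=CH–C(OMe)=CH2, ketene carbon and methoxyvinyl group cis | COCOc1cc(OC)cc(OC)c1[C@@H](O[Si](C)(C)C(C)(C)C)[C@H]1[C@H](C(=C=O)/C(O[Si](C(C)C)(C(C)C)C(C)C)=C\C(OC)=C)C=C(C)CC1(C)C | intermediate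
31 | 5-methoxy-3-(triisopropylsilyloxy)cyclohexa-2,4-dien-1-one carrying the cyclohexenyl group at C2 | COCOc1cc(OC)cc(OC)c1[C@@H](O[Si](C)(C)C(C)(C)C)[C@H]1[C@H](C2=C(O[Si](C(C)C)(C(C)C)C(C)C)C=C(OC)CC2=O)C=C(C)CC1(C)C | intermediate
32 | 2-[(1R,6S)-6-{(S)-(tert-butyldimethylsilyloxy)[2,4-dimethoxy-6-(methoxymethoxy)phenyl]methyl}-3,5,5-trimethylcyclohex-2-en-1-yl]-5-methoxy-3-(triisopropylsilyloxy)phenol | COCOc1cc(OC)cc(OC)c1[C@@H](O[Si](C)(C)C(C)(C)C)[C@H]1[C@H](c2c(O)cc(OC)cc2O[Si](C(C)C)(C(C)C)C(C)C)C=C(C)CC1(C)C | intermediate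
33 | tert-butyl{(S)-{(1S,2R)-2-[2,4-dimethoxy-6-(triisopropylsilyloxy)phenyl]-4,6,6-trimethylcyclohex-3-en-1-yl}[2,4-dimethoxy-6-(methoxymethoxy)phenyl]methoxy}dimethylsilane | COCOc1cc(OC)cc(OC)c1[C@@H](O[Si](C)(C)C(C)(C)C)[C@H]1[C@H](c2c(OC)cc(OC)cc2O[Si](C(C)C)(C(C)C)C(C)C)C=C(C)CC1(C)C | intermediate
34 | aryl trimethylsilyl ether: 33 with the ring-A methoxymethyl group replaced by SiMe3 | C[Si](C)(C)Oc1cc(OC)cc(OC)c1[C@@H](O[Si](C)(C)C(C)(C)C)[C@H]1[C@H](c2c(OC)cc(OC)cc2O[Si](C(C)C)(C(C)C)C(C)C)C=C(C)CC1(C)C | intermediate
35 | 2-[(1R,6S)-6-{(S)-(tert-butyldimethylsilyloxy)(2-hydroxy-4,6-dimethoxyphenyl)methyl}-3,5,5-trimethylcyclohex-2-en-1-yl]-3,5-dimethoxyphenol | Oc1cc(OC)cc(OC)c1[C@@H](O[Si](C)(C)C(C)(C)C)[C@H]1[C@H](c2c(OC)cc(OC)cc2O)C=C(C)CC1(C)C | intermediate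
36 | 2-[(1R,6S)-6-{(S)-(tert-butyldimethylsilyloxy)[2,4-dimethoxy-6-(propioloyloxy)phenyl]methyl}-3,5,5-trimethylcyclohex-2-en-1-yl]-3,5-dimethoxyphenyl propiolate | C#CC(=O)Oc1cc(OC)cc(OC)c1[C@@H](O[Si](C)(C)C(C)(C)C)[C@H]1[C@H](c2c(OC)cc(OC)cc2OC(=O)C#C)C=C(C)CC1(C)C | intermediate
37 | 8-[(1R,6S)-6-{(S)-(tert-butyldimethylsilyloxy)(5,7-dimethoxy-2-oxo-2H-chromen-8-yl)methyl}-3,5,5-trimethylcyclohex-2-en-1-yl]-5,7-dimethoxy-2H-chromen-2-one | COc1cc(OC)c2ccc(=O)oc2c1[C@@H](O[Si](C)(C)C(C)(C)C)[C@H]1[C@H](c2c(OC)cc(OC)c3ccc(=O)oc23)C=C(C)CC1(C)C | intermediate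
38 | 8-[(1R,6S)-6-{(S)-(5,7-dimethoxy-2-oxo-2H-chromen-8-yl)(hydroxy)methyl}-3,5,5-trimethylcyclohex-2-en-1-yl]-5,7-dimethoxy-2H-chromen-2-one (CNP0324863.2) | COc1cc(OC)c2ccc(=O)oc2c1[C@@H](O)[C@H]1[C@H](c2c(OC)cc(OC)c3ccc(=O)oc23)C=C(C)CC1(C)C | target

## Step count and least certain steps

Total: 23 steps. Longest linear sequence: 19 steps (1–3, 6–9, 11–16, 18–23), counted from (triisopropylsilyl)acetylene; the isophorone branch is one step shorter.

**Step 18 (key step).** The alkoxy group stabilises cyclobutenone 27 as a vinylogous ester, so ring opening to 28 may need a temperature at which the siloxyalkyne degrades or the vinylketene dimerises. The phenol formed may also be acylated by excess ketene. Fallback, setting out from 25 and returning at 32: the same vinylketene is generated at room temperature by a photochemical Wolff rearrangement. Purchased 3,3-dimethoxybutan-2-one loses methanol under acid catalysis to give 3-methoxybut-3-en-2-one F1. Trifluoroacetylation (LiN(SiMe3)2, CF3CO2CH2CF3) gives 1,1,1-trifluoro-5-methoxyhex-5-ene-2,4-dione F2. Regitz diazo transfer with cleavage of the trifluoroacetyl group (MsN3, Et3N, H2O) gives 1-diazo-3-methoxybut-3-en-2-one F3. Irradiation of F3 with 25 (300–350 nm, ClCH2CH2Cl, rt, then 80 °C) should give 28 and, through 29–31, phenol 32.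

**Step 7.** The tert-alkyl group on the enolate carbon is axial in the chair transition state. Leakage through a boat transition state or incomplete enolate geometry would erode the anti (ring-trans) selectivity, and C1 cannot be repaired later by equilibration. Fallback, setting out from acid 8 and returning at 11: both large groups are placed equatorial by changing alkene and enolate geometry together.
- Cadiot–Chodkiewicz coupling of purchased (R)-but-3-yn-2-ol with purchased (bromoethynyl)triisopropylsilane (CuCl, NH2OH·HCl, n-BuNH2) gives (R)-6-(triisopropylsilyl)hexa-3,5-diyn-2-ol F4.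
- Semihydrogenation of the unhindered alkyne (H2, Pd on CaCO3 poisoned with Pb(OAc)2, quinoline) gives (R,Z)-6-(triisopropylsilyl)hex-3-en-5-yn-2-ol F5.
- Steglich esterification with 8 gives (R,Z)-6-(triisopropylsilyl)hex-3-en-5-yn-2-yl 3,3,5-trimethylhex-5-enoate F6.
- Enolisation in THF/DMPU (LiN(iPr)2, then Me3SiCl) gives the (Z)-trimethylsilyl ketene acetal F7, whose chair rearrangement (tert-alkyl equatorial, slim alkynyl axial) should give the same silyl ester 11.

**Step 13.** The twisted, doubly ortho-substituted aryl ketone may not react through the Felkin–Anh conformer, giving poor or reversed facial selectivity, or it may be reduced sluggishly. Fallback, setting out from 14 and returning at 20: if hydride addition favours the wrong epimer, aryl addition to the aldehyde should, by the same model with the roles exchanged, favour the right one. The major epimer of 18 from step 11 is then separated and used as 20, and steps 12 and 13 are dropped. This fallback makes no new compound (entry F0).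

**Step 16.** Oxygen transfer to the hindered acetylide may be incomplete, with protonation returning 22, and the ynolate may be lost by silylation on carbon or by hydrolysis on isolation. Fallback, setting out from 22 and returning at 24: the ynolate is made from an ester instead of the acetylide.
- Anti-Markovnikov hydration of the alkyne (dicyclohexylborane, then NaBO3) gives the C2 acetaldehyde F8 (C2–CH2–CHO in place of C2–C≡CH).
- Pinnick oxidation (NaClO2, NaH2PO4, 2-methylbut-2-ene) gives the C2 acetic acid F9.
- Me3SiCHN2 gives the methyl ester F10.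
- Twofold enolate bromination (LiN(SiMe3)2, BrCl2C–CCl2Br) gives the α,α-dibromo ester F11.
- Lithium–bromine exchange (tBuLi, THF, −78 °C to 0 °C) with loss of methoxide should give ynolate 24, which is silylated as in step 16.

## Further compounds

F1 | step 18 | 3-methoxybut-3-en-2-one | C=C(OC)C(C)=O
F2 | step 18 | 1,1,1-trifluoro-5-methoxyhex-5-ene-2,4-dione | C=C(OC)C(=O)CC(=O)C(F)(F)F
F3 | step 18 | 1-diazo-3-methoxybut-3-en-2-one | C=C(OC)C(=O)C=[N+]=[N-]
F4 | step 7 | (R)-6-(triisopropylsilyl)hexa-3,5-diyn-2-ol | C[C@@H](O)C#CC#C[Si](C(C)C)(C(C)C)C(C)C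
F5 | step 7 | (R,Z)-6-(triisopropylsilyl)hex-3-en-5-yn-2-ol | C[C@@H](O)/C=C\C#C[Si](C(C)C)(C(C)C)C(C)C
F6 | step 7 | (R,Z)-6-(triisopropylsilyl)hex-3-en-5-yn-2-yl 3,3,5-trimethylhex-5-enoate | C=C(C)CC(C)(C)CC(=O)O[C@H](C)/C=C\C#C[Si](C(C)C)(C(C)C)C(C)C
F7 | step 7 | (Z)-trimethylsilyl ketene acetal of F6 (silyloxy cis to the tert-alkyl group) | C=C(C)CC(C)(C)/C=C(\O[Si](C)(C)C)O[C@H](C)/C=C\C#C[Si](C(C)C)(C(C)C)C(C)C
F0 | step 13 | none | none
F8 | step 16 | C2 acetaldehyde: 22 with C2–CH2–CHO in place of C2–C≡CH | COCOc1cc(OC)cc(OC)c1[C@@H](O[Si](C)(C)C(C)(C)C)[C@H]1[C@H](CC=O)C=C(C)CC1(C)C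
F9 | step 16 | C2 acetic acid: 22 with C2–CH2–CO2H in place of C2–C≡CH | COCOc1cc(OC)cc(OC)c1[C@@H](O[Si](C)(C)C(C)(C)C)[C@H]1[C@H](CC(=O)O)C=C(C)CC1(C)C
F10 | step 16 | methyl ester of F9 | COCOc1cc(OC)cc(OC)c1[C@@H](O[Si](C)(C)C(C)(C)C)[C@H]1[C@H](CC(=O)OC)C=C(C)CC1(C)C
F11 | step 16 | α,α-dibromo ester of F10 (C2–CBr2–CO2Me) | COCOc1cc(OC)cc(OC)c1[C@@H](O[Si](C)(C)C(C)(C)C)[C@H]1[C@H](C(Br)(Br)C(=O)OC)C=C(C)CC1(C)C
A1 | alternative 1 | bis(allyl ether) carbinol with all three stereocentres | C=CCOc1cc(OC)cc(OC)c1[C@@H](O)[C@H]1[C@H](c2c(OC)cc(OC)cc2OCC=C)C=C(C)CC1(C)C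
A2 | alternative 1 | C1 pinacol boronic ester carrying the ring-B aryl group at C2 | CC2(C)OB(OC2(C)C)[C@H]1[C@H](c3c(OC)cc(OC)cc3OCC=C)C=C(C)CC1(C)C
A3 | alternative 1 | [2-(allyloxy)-4,6-dimethoxyphenyl]lithium | [Li]c1c(OC)cc(OC)cc1OCC=C
A4 | alternative 2 | triethylsilyl ether of the target | COc1cc(OC)c2ccc(=O)oc2c1[C@@H](O[Si](CC)(CC)CC)[C@H]1[C@H](c2c(OC)cc(OC)c3ccc(=O)oc23)C=C(C)CC1(C)C
A5 | alternative 2 | bis(aryl propiolate) with the carbinol as triethylsilyl ether | C#CC(=O)Oc1cc(OC)cc(OC)c1[C@@H](O[Si](CC)(CC)CC)[C@H]1[C@H](c2c(OC)cc(OC)cc2OC(=O)C#C)C=C(C)CC1(C)C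
A6 | alternative 3 | trans-4-aroyl-5-aryl-3,3-dimethylcyclohexanone | COc1cc(OC)c(C(=O)[C@H]2[C@H](c3c(OC)cc(OC)cc3OCOC)CC(=O)CC2(C)C)c(O)c1
A7 | alternative 3 | (E)-1-(2-hydroxy-4,6-dimethoxyphenyl)-3-[2,4-dimethoxy-6-(methoxymethoxy)phenyl]prop-2-en-1-one | COCOc1cc(OC)cc(OC)c1/C=C/C(=O)c1c(O)cc(OC)cc1OC
A8 | alternative 3 | 4-methyl-2-(trimethylsilyloxy)penta-1,3-diene | C=C(O[Si](C)(C)C)C=C(C)C
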